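The runs were computed on assumed constants.

The substrate is the small charge here, 0.30 M against 1.50 M of first nucleophile, so it is the limiting reagent and you write its balance. Each substrate either becomes target or is lost by a rival path. The first nucleophile is in excess, so treat its concentration as constant.

in all of them: substrate 0.30 M

| charge | first nucleophile | solid second nucleophile | temperature | remark | time |
|---|---|---|---|---|---|
| west | 0.75 M | 0.30 M | −25 °C | run made earlier |  |
| south-east | 1.1 M | 0.30 M | 0 °C | run made earlier |  |
| south-west | 1.5 M | 0.15 M | −25 °C | run made earlier |  |
| Thursday's | 1.50 M | 0.300 M | 0 °C |  | 5.0 h |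
| Tuesday's | 1.50 M | 0.300 M | −20 °C |  | 5.0 h |
| Saturday's | 1.50 M | 0.300 M | 20 °C |  | 5.0 h |

| run | time / h | target / % |
|---|---|---|
| west | 3.00 | 6.7 |
| west | 5.00 | 11.1 |
| west | 8.00 | 15.2 |
| west | 10.0 | 17.2 |
| south-east | 0.833 | 24.0 |
| south-east | 1.50 | 25.2 |
| south-east | 2.50 | 26.5 |
| south-east | 3.00 | 27.4 |
| south-west | 1.33 | 4.6 |
| south-west | 3.00 | 10.3 |
| south-west | 6.00 | 18.9 |
| south-west | 10.0 | 26.9 |

(each reading ± 0.5 percentage points)

- the earlier runs were read with a standard deviation of 0.5 percentage points
- at the start none of the solid second nucleophile is in solution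

1. the flask with the highest amount of target, in percent of the substrate charged ("all alike" if they lie within 1.5 percentage points) (Thursday's / Tuesday's / Saturday's / all alike)
2. final target, as a percentage of the substrate charged, in Thursday's
3. final target, as a percentage of the substrate charged, in Tuesday's
4. final target, as a percentage of the substrate charged, in Saturday's

Turn the first nucleophile first. Suppose the rival path ignores it. Then target's share of spent substrate is c(first nucleophile)/(c(first nucleophile) + K). The south-east run has nearly stopped, since its last two readings differ by 0.9 percentage points. Its 27.4% at 1.1 M gives 2.91 M. This K is the split concentration: the c(first nucleophile) at which target and the rival path take equal shares. For Thursday's flask, at the same temperature, the share is 34.0%.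

Now turn the temperature. The two cold runs share a clock, so their readings at 10.0 h stand in the ratio of their shares, 1.56. That gives 1.94 M at −25 °C, less than at 0 °C. Warming therefore favours the rival path. I leave the solid out of this, which is a guess, because the cold runs also differ in solid.

Saturday's flask, at 20 °C, is warmer than Thursday's. So if K keeps rising with temperature, I expect Saturday's share to fall short of Thursday's 34.0%. Tuesday's flask, at −20 °C, stands close to the cold runs, and their K gives a share of 43.6% at 1.50 M. I expect Tuesday's flask to stop short of that share in 5.0 h, for the south-west run still gained 8 points in its last 4.00 h.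

The forecast differs from my reckoning. It names Saturday's, with 33% on Thursday, 24% on Tuesday and 42% on Saturday. It says “Saturday has a similar burst but faster creep”.

The flasks give Thursday's as the highest: 33.7% on Thursday, 26.0% on Tuesday and 28.1% on Saturday.

    substrate → intermediate (k = 0.203 h⁻¹, Ea = 74.0 kJ mol⁻¹)
    first nucleophile + intermediate → target (k = 7.08 L mol⁻¹ h⁻¹, Ea = 63.0 kJ mol⁻¹)
    second nucleophile + intermediate → other capture product (k = 16.2 L mol⁻¹ h⁻¹, Ea = 62.0 kJ mol⁻¹)
    intermediate → solvolysis product (k = 14.7 h⁻¹, Ea = 72.0 kJ mol⁻¹)
    2 second nucleophile → homo dimer (k = 6.22 L mol⁻¹ h⁻¹, Ea = 42.0 kJ mol⁻¹)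
    solid second nucleophile ⇌ second nucleophile, rate k6*(cs6 - [second nucleophile]) while solid is left; crystals form when [second nucleophile] > cs6 (solubility = 0.0960 M, k = 0.121 h⁻¹)
    (constants at −20 °C)

Saturday's flask converted 100% of its substrate, and at 50.0 h its target still stands at 28.1%. Its 28.1% corresponds to a split concentration of 3.84 M, above the 2.91 M of 0 °C. Solvolysis product took 71.8%, and with that step removed, Saturday's target reaches 99.9%. On the neighbour of Thursday's flask with 0.90 M of first nucleophile, K gives 23.6%. That flask gives 23.3%.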